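At 4.00 h Thursday's flask reads 80.8 % of target, and the question is what it holds at 20 h and which change gives more.

| flask | starting material | gas phase | protic impurity | remark | time |
|---|---|---|---|---|---|
| Thursday's | 0.80 M | 61 mM (held) | 0.080 M | the very flask that is asked about, followed so far |  |
| Tuesday's | 0.80 M | 61 mM (held) | 0.040 M | run made earlier |  |
| flask | 0.80 M | 61 mM (held) | 0.0800 M |  | 20 h |

| Thursday's: time / h | Thursday's: target / % | Tuesday's: time / h | Tuesday's: target / % |
|---|---|---|---|
| 0.250 | 14.1 | 2.00 | 77.2 |
| 0.667 | 36.9 | 4.00 | 81.4 |
| 1.50 | 66.6 | 6.00 | 81.5 |
| 4.00 | 80.8 | 8.00 | 82.7 |

(scatter of a reading: 1 percentage point)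

- target at 20 h, in percent of the starting material charged
- the change that raises the amount of target at 20 h, in percent of the starting material charged most ("none" if none brings more than 2 percentage points) (noon / midnight / none)
- amount of target at 20 h, in percent of the starting material charged, after midnight

- noon: doubling the saturation concentration of gas phase, all else as stated
- midnight: doubling the transfer coefficient of the gas phase, all else as stated

- at the start none of the gas phase is in solution

I read Thursday's table row by row. The first two rows give 0.451 M/h and then 0.437 M/h of target. At that pace the saturation amount of 61 mM lasts 8.12 min, so gas must keep entering the solution throughout this stretch. The third row slows to 0.285 M/h, so there the starting material counts too.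

The fourth row meets Tuesday's flat readings. Tuesday's 81.4 % at 4.00 h differs by 0.6 percentage points from Thursday's, with the impurity twice as high on Thursday. These four readings average 81.6 %, which is my answer for 20 h.

Now I follow one molecule: it waits its turn for gas, and I assume a steady leak per hour while it waits. This gives the odds of loss, lost over target, the inverse of a selectivity factor: 0.225. At fixed gas settings I scale them with the charge, and target is 1/(1 + odds).

Noon doubles the ceiling on [dissolved gas], so I cut the odds to half, giving 89.9 %. Midnight speeds the transfer but leaves that ceiling where it is, so I guess a cut of a quarter, giving 85.5 %.

The forecast gives 82 %, noon as best, and 83 % after midnight, lower than my figure, holding that “Either way, raising saturation lifts it”.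

The flask gives 81.3 % at 20 h and 85.0 % after midnight; noon is best, adding 8 points against 3.8 points for midnight.

    gas phase ⇌ dissolved gas, rate k1*(csat - [dissolved gas]) (kL = 13.5 /h)
    starting material + dissolved gas → target (k = 31.9 /M/h)
    starting material → side product A (k = 0.197 /h)
    dissolved gas + protic impurity → quenched reagent (k = 0.625 /M/h)
    starting material + target → side product B (k = 0.0424 /M/h)

The same odds go to the neighbour charged with 1.4 M of starting material, other charges and time held. Its charge is 1.75 times this flask's, so the odds become 0.395 and the target 71.7 %. That neighbour gives 75.4 % of target, with 20.9 % side product A and 3.70 % side product B.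

The numbers in the tables are simulated for an exercise, and the scatter is random.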